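**Charge ratio.** The ratio c_X/c_J in the charge of these four flasks, 95.0%, is the X ceiling: if each Q costs one X, then Q, bound forms counted, together with anything made from it, can't pass that share of the J charged. That makes X the limiting reagent here, whereas Saturday's run held 2.09 X per J.

the same everywhere: J 0.22 M
- Tuesday's: X 0.29 M; temperature 35 °C; run made earlier
- Saturday's: X 0.46 M; temperature 68 °C; run made earlier
- winter: X 0.209 M; temperature 50 °C; time 40 h
- autumn: X 0.209 M; at 20 °C until 20 h, from then on at 80 °C; time 40 h
- dawn: X 0.209 M; temperature 20 °C; time 40 h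
- spring: X 0.209 M; temperature 80 °C; time 40 h

| run | time / h | Q / % | J / % |
|---|---|---|---|
| Tuesday's | 5.00 | 0 | 89.0 |
| Tuesday's | 10.0 | 0 | 81.0 |
| Tuesday's | 20.0 | 1.4 | 70.1 |
| Tuesday's | 30.0 | 2.7 | 61.2 |
| Tuesday's | 60.0 | 8.2 | 44.6 |
| Saturday's | 2.50 | 16.7 | 23.4 |
| Saturday's | 5.00 | 30.6 | 18.4 |
| Saturday's | 8.00 | 47.8 | 13.5 |
| Saturday's | 10.0 | 53.5 | 12.2 |
| Saturday's | 12.0 | 57.6 | 10.8 |

(each reading ± 1 percentage point)

1. the flask that comes out highest in amount of Q, in percent of the J charged, or "all alike" when all lie within 1.5 percentage points (winter / autumn / dawn / spring / all alike)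
2. Q at the end, in percent of the J charged, winter
3. Q at the end, in percent of the J charged, autumn
4. Q at the end, in percent of the J charged, dawn
5. Q at the end, in percent of the J charged, spring

- a reading or a percentage of Q counts all its forms, free or not
- a reading of J is of its free form alone

**Fast rung.** In Saturday's run J reads down to a quarter by 2.50 h, while Q takes until 8.00 h to read about half, so the loss of J runs ahead of Q and at 2.50 h 59.9% stands in neither column, which you take for an unseen complex with X.

**Slow rung.** The passage into Q comes next, and Saturday's last reading doesn't show its end: at 12.0 h Q reads 57.6%, having gained 4.1 percentage points in the last 2.00 h, and 31.6% still stands unseen.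

**Second round.** So you take Saturday's last Q as a first answer and go round once more, supposing that the unseen share turns into Q as well, which gives 89.2%, and you hold that against the ceiling, which it stays under. That is your own estimate for spring, which runs hotter and longer than Saturday's run.

**The forecast.** It names spring and gives winter 30%, autumn 60%, dawn 0.2% and spring 60%, from 47% to 73%, on the ground that “The Saturday slowdown suggests reversal”; your spring figure differs from it.

**The result.** Winter gives 21.6%, autumn 78.0%, dawn 0.0770% and spring 82.8%, the highest, which lies below your 89.2%, while the forecast's spring figure is what you get with Saturday's last reading taken over. In spring half of the turnover of JX into Q is done by 3.41 h, far sooner than the end. After 40.0 h the free X stands at 2.9% of its own charge, and Q with E comes to 92.0% against the ceiling of 95.0%.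

    J + X ⇌ JX (K = 11.0 M⁻¹, k = 0.00655 M⁻¹ min⁻¹, Ea = 92.0 kJ mol⁻¹, ΔH = −9.00 kJ mol⁻¹)
    JX → Q (k = 3.56 × 10⁻⁴ min⁻¹, Ea = 103 kJ mol⁻¹)
    J + Q ⇌ JQ, settled at all times (K = 5.68 M⁻¹, ΔH = −74.0 kJ mol⁻¹)
    Q ⇌ E (K = 0.560, k = 5.54 × 10⁻⁴ min⁻¹, Ea = 105 kJ mol⁻¹, ΔH = −51.0 kJ mol⁻¹)
    (constants at 50 °C)

**Second flask.** Charge spring with 0.55 M of J and the ceiling drops to 38.0%. The flask gives Q 34.7% and E 3.31%, together 38.0%, with X at 0%.

The readings are calculated on assumed constants.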